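The numbers in the tables were computed with constants of no real substance, noise included.

I decided to leave the clock out and ask where Q goes rather than how fast it goes.

| flask | Q | E | remark | time |
|---|---|---|---|---|
| dawn | 0.25 M | 42 mM | run made earlier |  |
| noon | 0.25 M | 210 mM | run made earlier |  |
| theta | 0.25 M | 180 mM |  | 40 min |
| delta | 0.25 M | 70 mM |  | 40 min |
| epsilon | 0.25 M | 28 mM |  | 40 min |

| run | time / min | G / % | D / % | Q / % | L / % |
|---|---|---|---|---|---|
| dawn | 5.00 | 44.8 | 2.0 | 32.8 | 4.9 |
| dawn | 10.0 | 68.5 | 0.7 | 11.5 | 0.9 |
| dawn | 15.0 | 77.3 | 0 | 2.9 | 0.8 |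
| dawn | 20.0 | 79.8 | 0.8 | 2.2 | 0 |
| noon | 2.50 | 73.5 | 4.2 | 10.0 | 9.1 |
| noon | 8.00 | 95.9 | 0 | 0.2 | 0.3 |
| noon | 12.0 | 97.0 | 0.6 | 0.8 | 0 |
| noon | 20.0 | 96.3 | 0 | 0.3 | 0.4 |

(each reading ± 0.5 percentage points)

1. which of these there is most of at the end, counted by the Q in it, theta (L / G / D / Q)
2. which of these there is most of at the end, counted by the Q in it, delta (L / G / D / Q)
3. which of these there is most of at the end, counted by the Q in it, epsilon (L / G / D / Q)
4. final amount of the leader among these, as a percentage of the Q charged, in theta
5. final amount of the leader among these, as a percentage of the Q charged, in delta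
6. final amount of the leader among these, as a percentage of the Q charged, in epsilon

- percentages count the Q that a species holds: one Z counts as two
- steps that have been proposed: Q + E -> D; D -> L; L -> E + G; 2 E -> X; 2 Q -> Z

At 20.0 min dawn held 79.8 % of its Q charge as G and noon held 96.3 %, yet E is handed back at each round by L -> E + G, so a larger charge of it looks as if it should bring speed rather than more product. Waiting does not close this gap of 16 percentage points, because Q, D and L together read 3.00 % in dawn at that time, far smaller.

The answer lies in dividing one road by the other. With q the fraction of the Q charge still free and e the fraction of the E charge still free, 2 Q -> Z goes with the square of Q and Q + E -> D with Q times E, so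

Z road / catalyst road ∝ (Q charge / E charge) × q / e

Time has dropped out of this ratio, and the charges stand in it beside q / e. I therefore took as my measure the loss ratio R (a selectivity factor), the fraction of the charge not in G divided by the fraction g in G, counting what dawn still held as Q, D and L as lost, which leans low on G:

R, dawn = 0.253; R, noon = 0.0384

E rose by a factor of 5.00 and R fell by a factor of 6.59, a little steeper than in proportion, so I kept the loss exponent, the power of (Q charge / E charge) that I took R to follow, as a reading with the scatter of these two runs, whose Q charges were equal: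

n = 1.17 

With g = 1 / (1 + R), I reckoned G at 95.6 % for theta, 87.8 % for delta and, with R = 0.407, 71.1 % for epsilon.

The forecast named G as leader in theta, G in delta and G in epsilon, at 96 %, 88 % and 71 %, on the ground of “a second-order side reaction competes with a catalytic path first-order in Q”.

The flasks gave G in theta, G in delta and G in epsilon, at 95.5 %, 88.2 % and 74.6 %, and the forecast held.

    Q + E → D (k = 8.60 M⁻¹ min⁻¹)
    D → L (k = 3.00 min⁻¹)
    L → E + G (k = 2.00 min⁻¹)
    2 E → X (k = 1.30 M⁻¹ min⁻¹)
    2 Q → Z (k = 0.170 M⁻¹ min⁻¹)

At the start of epsilon, with its charges as they stood, Q + E -> D used Q 2.83 times as fast as 2 Q -> Z, and at 40.0 min that ratio stood at 150, with 24.8 % of the charge in Z. Epsilon's own R came to 0.341. Carried with n to a flask like epsilon but charged with 0.10 M of Q, it becomes 0.117, which gives G at 89.5 %, and that flask stood at 89.6 %.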